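Rings: A pyrrole, B azepine, C carbocycle, D fused lactone, E side-chain lactone. Retrosynthesis: ring E is cut off ring A first (acyl C–C bond, then C–O); ring C is then cut in one stroke at C9–CH(Et) and at pyrrole C1–CH(ring D).
This leaves an alkenylboronate of the pyrrolo[1,2-a]azepine (rings A, B) and the flat (Z)-3-methyl-5-propylidenefuran-2(5H)-one (ring D plus the ethyl-bearing carbon).
Forward order: ring B by Dieckmann closure, then the boronate, then the union that closes ring C as a formal [3+3] annulation with ring D carried in, then ring E from the ester.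
Enabling feature: C9–C9a–C1 is a 1,3-dinucleophile (alkenyl carbon through its C–B bond, pyrrole β-carbon). The exocyclic carbon and the ring β-carbon of the ylidenebutenolide are a 1,3-dielectrophile; its second site is armed only after the first addition has passed through an aromatic 2-oxyfuran.
Stereochemistry: the ethyl-bearing carbon is set by a chiral diene–rhodium catalyst and the three ring D centres are relayed from it in the same operation. The ring E methyl centre is bought, and the ring E carbinol is set by Noyori transfer hydrogenation.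

Key step: step 7

Assumption: the sense of induction of the chiral ligands in step 10 and in its fallback is taken from the closest analogies; if it proves opposite, the mirror-image ligand is used.
Assumption: dimethyl 1H-pyrrole-2,5-dicarboxylate is treated as purchasable (otherwise one esterification from the commercial diacid).

Step 1
Reactants: 1 dimethyl 1H-pyrrole-2,5-dicarboxylate; 2 methyl 5-bromopentanoate
Product: 3 dimethyl 1-(5-methoxy-5-oxopentyl)-1H-pyrrole-2,5-dicarboxylate
Conditions: K2CO3, DMF, 60 °C
Reagents that add atoms: none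
Why: N-alkylation (SN2) of the acidic N–H between two esters by a primary bromide; no stereocentre is formed.

Step 2
Reactants: 3 dimethyl 1-(5-methoxy-5-oxopentyl)-1H-pyrrole-2,5-dicarboxylate
Product: 4 dimethyl 9-oxo-6,7,8,9-tetrahydro-5H-pyrrolo[1,2-a]azepine-3,8-dicarboxylate
Conditions: NaH (2.5 equiv), MeOH (cat.), THF, 65 °C; aq HCl
Reagents that add atoms: none
Why: Dieckmann condensation of the side-chain ester enolate onto one of the two equivalent ring esters should close ring B under thermodynamic control, driven by deprotonation of the β-keto ester.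

Step 3
Reactants: 4 dimethyl 9-oxo-6,7,8,9-tetrahydro-5H-pyrrolo[1,2-a]azepine-3,8-dicarboxylate
Product: 5 methyl 9-oxo-6,7,8,9-tetrahydro-5H-pyrrolo[1,2-a]azepine-3-carboxylate
Conditions: LiCl, H2O (2 equiv), DMSO, 140 °C
Reagents that add atoms: none
Why: Krapcho dealkoxycarbonylation should remove only the ester β to the ketone, because only that carboxylate can lose CO2 to a stabilised enolate.

Step 4
Reactants: 5 methyl 9-oxo-6,7,8,9-tetrahydro-5H-pyrrolo[1,2-a]azepine-3-carboxylate
Product: 6 methyl 9-(trifluoromethylsulfonyloxy)-6,7-dihydro-5H-pyrrolo[1,2-a]azepine-3-carboxylate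
Conditions: KN(SiMe3)2, THF, −78 °C; PhNTf2, −78 → 0 °C; aq NH4Cl
Reagents that add atoms: N-phenylbis(trifluoromethanesulfonimide), O=S(=O)(N(c1ccccc1)S(=O)(=O)C(F)(F)F)C(F)(F)F
Why: Enol triflate formation; the ketone can enolise only toward C-8, so the C8=C9 double bond of the target is fixed here without regiochemical doubt.

Step 5
Reactants: 6 methyl 9-(trifluoromethylsulfonyloxy)-6,7-dihydro-5H-pyrrolo[1,2-a]azepine-3-carboxylate
Product: 7 methyl 9-(4,4,5,5-tetramethyl-1,3,2-dioxaborolan-2-yl)-6,7-dihydro-5H-pyrrolo[1,2-a]azepine-3-carboxylate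
Conditions: B2pin2, PdCl2(PPh3)2 (3 mol %), PPh3 (6 mol %), KOPh, toluene, 50 °C
Reagents that add atoms: bis(pinacolato)diboron, CC1(C)OB(OC1(C)C)B1OC(C)(C)C(C)(C)O1
Why: Miyaura borylation of an alkenyl triflate (oxidative addition to zerovalent palladium, transmetalation with the phenoxide-activated diboron) turns C-9 into a regiodefined alkenyl nucleophile.

Step 6
Reactants: 8 3-methylfuran-2(5H)-one; 9 propanal
Product: 12 (Z)-3-methyl-5-propylidenefuran-2(5H)-one, via silyloxyfuran 10 (not isolated), via aldol silyl ether 11 (not isolated)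
Conditions: t-BuMe2SiOTf, i-Pr2NEt, CH2Cl2, 0 → 23 °C; then DBU, 23 °C
Reagents that add atoms: none
Why: One-pot vinylogous Mukaiyama aldol condensation: soft enolisation to the 2-silyloxyfuran, aldol addition at furan C-5, then E1cB loss of silanol; the Z alkene is the thermodynamic isomer and no stereocentre remains.

Step 7
Reactants: 7 methyl 9-(4,4,5,5-tetramethyl-1,3,2-dioxaborolan-2-yl)-6,7-dihydro-5H-pyrrolo[1,2-a]azepine-3-carboxylate; 12 (Z)-3-methyl-5-propylidenefuran-2(5H)-one
Product: 16 tetracyclic lactone ester (rings A–D of the target; CO2Me on the pyrrole α-carbon; ethyl-bearing C S; pyrrole-bearing CH S; CH–O R; CH–CH3 R), via butenolide adduct 13 (not isolated), via silyloxyfuran 14 (not isolated), via silyl ketene acetal 15 (not isolated)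
Conditions: [RhCl(C2H4)2]2 (2.5 mol %), 2,5-diphenylbicyclo[2.2.2]octa-2,5-diene (5.5 mol %, the enantiomer that gives the S ethyl-bearing centre of 13), Et3N, 1,4-dioxane/H2O 10:1, 30 °C; volatiles removed, residue dried azeotropically (toluene); 2,6-lutidine, Me3SiOTf (excess), CH2Cl2, −40 → 23 °C; then MeOH, DBU, 23 °C
Reagents that add atoms: none
Why: Proposed new method: a hydroxo(diene) complex of monovalent rhodium takes the alkenyl group from boron and adds it to the exocyclic carbon of 12 (1,6-insertion, driven by formation of an aromatic rhodium 2-furanolate and helped by the α-methyl group, which retards 1,4-insertion at the ring β-carbon), and protonolysis gives butenolide 13; the closest known types are the rhodium–diene catalysed asymmetric conjugate alkenylation of unsaturated lactones and the rhodium-catalysed 1,6-addition of organoboron reagents to open-chain 2,4-dienoates. Me3SiOTf and 2,6-lutidine then convert 13 (both epimers) into the 2-silyloxyfuran 14, and its reversible protonation at the oxygen-bearing ring carbon gives an O-silylated furanonium ion that pyrrole C-1 attacks at its β-carbon, as in known silyl-triflate-promoted intramolecular Friedel–Crafts (Mukaiyama–Michael type) additions to butenolides. Ring C is thereby closed in a formal [3+3] annulation whose ring-forming event is a 6-exo-trig attack on the lactone C=C (6-enolendo in respect of the pyrrole C-1=C-9a unit), while ring D is carried in ready-made. The ethyl-bearing centre is set by the chiral diene on rhodium; the CH–O centre by Curtin–Hammett selection between the interconverting protonated epimers (only the one that places the ethyl group pseudo-axial, free of allylic strain against C-8–H, and anti to the C–O bond should reach a chair-like transition state); the pyrrole-bearing centre by the obligatory cis fusion of rings C and D; the CH–CH3 centre by DBU equilibration to the more stable lactone, in which the methyl group is trans to the neighbouring ring C carbon. The step needs 1,6- before 1,4-addition, attack by pyrrole C-1 instead of alkene carbon C-8 or the other pyrrole positions, and survival of the acid-sensitive alkenylpyrrole; these are secured by the α-methyl group and the aromatisation of the lactone, by ring size (a disfavoured five-membered enolendo closure is the only alternative for C-8) together with the ester at C-3 that occupies the free α-position, and by the same ester, which lowers the basicity of the alkenylpyrrole, together with the lutidine buffer.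

Step 8
Reactants: 16 tetracyclic lactone ester
Product: 18 tetracyclic lactone carboxylic acid (CO2H in place of the CO2Me of 16), via dilithium hydroxy dicarboxylate 17 (not isolated)
Conditions: LiOH, THF/MeOH/H2O, 50 °C; then 1 M HCl to pH 2–3, 23 °C
Reagents that add atoms: lithium hydroxide, [Li+].[OH-]
Why: Saponification of the pyrrole ester; ring D opens to the hydroxy carboxylate, which does not enolise, and should reclose on acidification because the γ-hydroxy acid is cis on ring C, so no stereocentre is touched.

Step 9
Reactants: 18 tetracyclic lactone carboxylic acid; 19 methyl (S)-3-bromo-2-methylpropanoate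
Product: 22 γ-keto ester (C(=O)CH2CH(CH3)CO2Me in place of the CO2H of 18; new side-chain CH–CH3 centre R), via zinc reagent 20 (not isolated), via acid chloride 21 (not isolated)
Conditions: 19, Zn, LiCl, THF, 40 °C (gives 20); 18, 1-chloro-N,N,2-trimethylprop-1-en-1-amine, CH2Cl2, 0 → 23 °C (gives 21); then 20, Pd(PPh3)4 (5 mol %), THF, 0 → 23 °C
Reagents that add atoms: none
Why: Negishi-type acylation of a zinc homoenolate by an acid chloride under zerovalent palladium catalysis; the neutral α-chloroenamine avoids Vilsmeier-type electrophiles, and the methyl-bearing centre comes unchanged from 19 because zinc sits on the neighbouring CH2.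

Step 10
Reactants: 22 γ-keto ester
Product: 24 CNP0324368.1 (target), via hydroxy ester 23 (not isolated)
Conditions: RuCl[(R,R)-TsDPEN](p-cymene) (2 mol %), HCO2Na, H2O/DMF, 40 °C; then toluene, 80 °C
Reagents that add atoms: none
Why: Noyori asymmetric transfer hydrogenation of the pyrrolyl (aryl-type) ketone under near-neutral conditions; the (R,R) ligand is expected to give the R carbinol by analogy with aryl alkyl ketones (catalyst control, the remote methyl centre has little say), and the γ-hydroxy ester should lactonise to the cis-2,4-disubstituted ring E.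

Compound list
1 | dimethyl 1H-pyrrole-2,5-dicarboxylate | COC(=O)c1ccc([nH]1)C(=O)OC | starting material
2 | methyl 5-bromopentanoate | COC(=O)CCCCBr | starting material
3 | dimethyl 1-(5-methoxy-5-oxopentyl)-1H-pyrrole-2,5-dicarboxylate | COC(=O)CCCCn1c(C(=O)OC)ccc1C(=O)OC | intermediate
4 | dimethyl 9-oxo-6,7,8,9-tetrahydro-5H-pyrrolo[1,2-a]azepine-3,8-dicarboxylate (racemic, enolisable at C-8) | COC(=O)C1CCCn2c(C(=O)OC)ccc2C1=O | intermediate
5 | methyl 9-oxo-6,7,8,9-tetrahydro-5H-pyrrolo[1,2-a]azepine-3-carboxylate | COC(=O)c1ccc2n1CCCCC2=O | intermediate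
6 | methyl 9-(trifluoromethylsulfonyloxy)-6,7-dihydro-5H-pyrrolo[1,2-a]azepine-3-carboxylate | COC(=O)c1ccc2n1CCCC=C2OS(=O)(=O)C(F)(F)F | intermediate
7 | methyl 9-(4,4,5,5-tetramethyl-1,3,2-dioxaborolan-2-yl)-6,7-dihydro-5H-pyrrolo[1,2-a]azepine-3-carboxylate | COC(=O)c1ccc2n1CCCC=C2B1OC(C)(C)C(C)(C)O1 | intermediate
8 | 3-methylfuran-2(5H)-one | CC1=CCOC1=O | starting material
9 | propanal | CCC=O | starting material
10 | tert-butyldimethyl[(3-methylfuran-2-yl)oxy]silane | Cc1ccoc1O[Si](C)(C)C(C)(C)C | intermediate
11 | 5-[1-(tert-butyldimethylsilyloxy)propyl]-3-methylfuran-2(5H)-one (diastereomer mixture) | CCC(O[Si](C)(C)C(C)(C)C)C1OC(=O)C(C)=C1 | intermediate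
12 | (Z)-3-methyl-5-propylidenefuran-2(5H)-one | CC/C=C1\OC(=O)C(C)=C1 | intermediate
13 | methyl 9-[(1S)-1-(4-methyl-5-oxo-2,5-dihydrofuran-2-yl)propyl]-6,7-dihydro-5H-pyrrolo[1,2-a]azepine-3-carboxylate (both epimers at furanone C-2) | CC[C@@H](C1=CCCCn2c(C(=O)OC)ccc12)C1OC(=O)C(C)=C1 | intermediate
14 | methyl 9-{(1S)-1-[4-methyl-5-(trimethylsilyloxy)furan-2-yl]propyl}-6,7-dihydro-5H-pyrrolo[1,2-a]azepine-3-carboxylate | CC[C@@H](C1=CCCCn2c(C(=O)OC)ccc12)c1cc(C)c(O[Si](C)(C)C)o1 | intermediate
15 | silyl ketene acetal of 16 (ring C closed; ring D as 2-trimethylsilyloxy-3-methyl-4,5-dihydrofuran) | CC[C@H]1C2=CCCCn3c(C(=O)OC)cc(c32)[C@H]2[C@@H]1OC(O[Si](C)(C)C)=C2C | intermediate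
16 | tetracyclic lactone ester: rings A–D of the target, CO2Me on the pyrrole α-carbon, configurations as in the target | CC[C@H]1C2=CCCCn3c(C(=O)OC)cc(c32)[C@H]2[C@@H]1OC(=O)[C@@H]2C | intermediate
17 | dilithium salt of the ring D-opened hydroxy dicarboxylic acid | CC[C@H]1C2=CCCCn3c(C(=O)[O-])cc(c32)[C@H]([C@@H](C)C(=O)[O-])[C@@H]1O.[Li+].[Li+] | intermediate
18 | tetracyclic lactone carboxylic acid (CO2H in place of the CO2Me of 16) | CC[C@H]1C2=CCCCn3c(C(=O)O)cc(c32)[C@H]2[C@@H]1OC(=O)[C@@H]2C | intermediate
19 | methyl (S)-3-bromo-2-methylpropanoate | BrC[C@@H](C)C(=O)OC | starting material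
20 | [(2S)-3-methoxy-2-methyl-3-oxopropyl]zinc bromide | Br[Zn]C[C@@H](C)C(=O)OC | intermediate
21 | acid chloride of 18 | CC[C@H]1C2=CCCCn3c(C(=O)Cl)cc(c32)[C@H]2[C@@H]1OC(=O)[C@@H]2C | intermediate
22 | γ-keto ester: methyl (2R)-2-methyl-4-oxo-4-(tetracyclic pyrrol-α-yl)butanoate | CC[C@H]1C2=CCCCn3c(C(=O)C[C@@H](C)C(=O)OC)cc(c32)[C@H]2[C@@H]1OC(=O)[C@@H]2C | intermediate
23 | hydroxy ester: methyl (2R,4R)-4-hydroxy-2-methyl-4-(tetracyclic pyrrol-α-yl)butanoate | CC[C@H]1C2=CCCCn3c([C@H](O)C[C@@H](C)C(=O)OC)cc(c32)[C@H]2[C@@H]1OC(=O)[C@@H]2C | intermediate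
24 | CNP0324368.1: ethyl-bearing C S, pyrrole-bearing CH S, ring D CH–O R, ring D CH–CH3 R, ring E CH–O R, ring E CH–CH3 R | CC[C@H]1C2=CCCCn3c([C@H]4C[C@@H](C)C(=O)O4)cc(c32)[C@H]2[C@@H]1OC(=O)[C@@H]2C | target

Total steps: 10. Longest linear sequence: 9 steps (1–5, then 7–10); step 6 is a one-step branch.

The three steps most likely to fail

Risk 1, at step 7 (it bears the label "Proposed new method:"). What may go wrong: the alkenyl–rhodium species may insert 1,4 at the ring β-carbon or be lost by protodeboronation before it reaches the remote exocyclic carbon, and facial discrimination at that flat, distant carbon may be poor.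
Fallback for step 7 (the C-9–CH(Et) bond is made by a precedented 1,4-addition to an open-chain enal and ring D is then built on the chain by standard carbonyl chemistry, instead of a 1,6-addition to the preformed ring D): setting out from 7, asymmetric Hayashi–Miyaura 1,4-addition to (E)-pent-2-enal ([RhCl(C2H4)2]2, 2,5-diphenylbicyclo[2.2.2]octa-2,5-diene of the appropriate hand for (R)-F1, KOH (cat.), 1,4-dioxane/H2O, 30 °C) should give the β-alkenyl aldehyde F1, with the ethyl-bearing centre set by the ligand. Amine-catalysed α-benzoyloxylation (dibenzoyl peroxide, (S)-2-(triphenylmethyl)pyrrolidine (10 mol %), hydroquinone (cat.), THF, 0 °C) should give the α-benzoyloxy aldehyde F2; the configuration of its new oxygen-bearing carbon is left open, because that centre is erased later in silyloxyfuran 14. Still–Gennari olefination (methyl 2-[bis(2,2,2-trifluoroethoxy)phosphoryl]propanoate, KN(SiMe3)2, 18-crown-6, THF, −78 °C) should give the (Z)-enoate benzoate F3. K2CO3 in MeOH (0 → 23 °C) should remove the benzoate to the γ-hydroxy (Z)-enoate F4, which closes in the same flask to butenolide 13, where the route is rejoined. Isolated 13 is carried on to 16 by the Me3SiOTf/2,6-lutidine and MeOH/DBU stages of step 7, which on their own are a silyl-triflate-promoted intramolecular Friedel–Crafts conjugate addition of known type.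

Risk 2, at step 2. What may go wrong: intermolecular Claisen condensation and oligomerisation may outrun closure of the seven-membered ring onto the weakly electrophilic pyrrole ester.
Fallback for step 2 (ring B closed by electrophilic acylation of the pyrrole instead of enolate acylation): setting out from 2, purchased methyl 1H-pyrrole-2-carboxylate F5 is N-alkylated (K2CO3, DMF, 60 °C) to the diester F6. The aliphatic ester alone is saponified (LiOH, 1 equiv, THF/H2O, 0 °C; then dilute HCl) to the pyrrolylpentanoic acid F7. Intramolecular Friedel–Crafts acylation at the only pyrrole α-carbon within reach (trifluoroacetic anhydride, cat. H3PO4, CH2Cl2) should give 5 directly, so that steps 2 and 3 are bypassed and the route is rejoined at 5.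

Risk 3, at step 10. What may go wrong: hydride transfer to the electron-rich pyrrolyl ketone may be slow, and the new carbinol centre may lose configuration by ionisation of the pyrrolylcarbinyl C–O bond.
Fallback for step 10 (carbinol centre made by C–C bond formation instead of ketone reduction): setting out from acid chloride 21 (made from 18 as in step 9), reduction with LiAlH(Ot-Bu)3 (THF, −78 °C) should give the pyrrole-α-carbaldehyde F8. Chromium-catalysed enantioselective 2-(alkoxycarbonyl)allylation with ethyl 2-(bromomethyl)acrylate (CrCl2, chiral bis(oxazolinyl)carbazole ligand, Mn, Me3SiCl, THF) should give the R homoallylic alcohol ester F9, which lactonises to the α-methylene lactone F10. Conjugate reduction with [(Ph3P)CuH]6 (toluene; aq NH4Cl), with protonation from the face away from the pyrrole, should give the cis lactone 24, where the route ends.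

Further compounds
F1 | step 7 | methyl 9-[(3R)-1-oxopentan-3-yl]-6,7-dihydro-5H-pyrrolo[1,2-a]azepine-3-carboxylate | CC[C@H](CC=O)C1=CCCCn2c(C(=O)OC)ccc12
F2 | step 7 | methyl 9-[(3S)-2-(benzoyloxy)-1-oxopentan-3-yl]-6,7-dihydro-5H-pyrrolo[1,2-a]azepine-3-carboxylate (configuration at C-2 of the side chain left open) | CC[C@H](C(OC(=O)c1ccccc1)C=O)C1=CCCCn2c(C(=O)OC)ccc12
F3 | step 7 | methyl (2Z,5S)-4-(benzoyloxy)-5-[3-(methoxycarbonyl)-6,7-dihydro-5H-pyrrolo[1,2-a]azepin-9-yl]-2-methylhept-2-enoate (configuration at C-4 left open) | COC(=O)/C(C)=C\C(OC(=O)c1ccccc1)[C@@H](CC)C1=CCCCn2c(C(=O)OC)ccc12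
F4 | step 7 | methyl (2Z,5S)-4-hydroxy-5-[3-(methoxycarbonyl)-6,7-dihydro-5H-pyrrolo[1,2-a]azepin-9-yl]-2-methylhept-2-enoate (configuration at C-4 left open) | COC(=O)/C(C)=C\C(O)[C@@H](CC)C1=CCCCn2c(C(=O)OC)ccc12
F5 | step 2 | methyl 1H-pyrrole-2-carboxylate (purchased) | COC(=O)c1ccc[nH]1
F6 | step 2 | methyl 1-(5-methoxy-5-oxopentyl)-1H-pyrrole-2-carboxylate | COC(=O)CCCCn1cccc1C(=O)OC
F7 | step 2 | 5-[2-(methoxycarbonyl)-1H-pyrrol-1-yl]pentanoic acid | OC(=O)CCCCn1cccc1C(=O)OC
F8 | step 10 | tetracyclic lactone aldehyde (CHO in place of the CO2H of 18) | CC[C@H]1C2=CCCCn3c(C=O)cc(c32)[C@H]2[C@@H]1OC(=O)[C@@H]2C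
F9 | step 10 | ethyl 2-[(2R)-2-hydroxy-2-(tetracyclic pyrrol-α-yl)ethyl]acrylate | CC[C@H]1C2=CCCCn3c([C@H](O)CC(=C)C(=O)OCC)cc(c32)[C@H]2[C@@H]1OC(=O)[C@@H]2C
F10 | step 10 | α-methylene analogue of 24 (ring E carries an exocyclic CH2 in place of CH3 and H) | CC[C@H]1C2=CCCCn3c([C@H]4CC(=C)C(=O)O4)cc(c32)[C@H]2[C@@H]1OC(=O)[C@@H]2C
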